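## Structural features

Mollicellin B (23) is an achiral depsidone. Ring A is a benzoyl ring carrying a C-methyl group, a phenol and a formyl group ortho to that phenol. It is tied to ring B twice, through an aryl ester and through a diaryl ether, so that a seven-membered dioxepinone lies between the two arenes. Ring B carries a third oxygen, para to the lactone oxygen, which with the neighbouring ring carbon belongs to a fused 2,2-dimethyl-2,3-dihydropyran-4-one. The other ring B positions hold a methyl group (between the lactone-oxygen carbon and the ketone-bearing carbon) and a single hydrogen (between the ether-oxygen and pyranone-oxygen carbons). There is no stereocentre, so no stereocentres stand next to each other and nothing has to be set or protected in that respect.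

The fragile groups are the aryl ester lactone (opened by alkoxides, prone to acyl shift in strong acid), the salicylaldehyde, the chromanone (retro-oxa-Michael under base) and, on the way, ring B at the hydroquinone level (autoxidation). The real difficulty is the pentasubstituted ring B, with three oxygens of three different kinds in a 1,2,4-pattern, together with a diaryl ether bond that is doubly ortho-substituted on ring A.

The key step uses one feature of ring B. The lactone-oxygen carbon and the pyranone-oxygen carbon are para, and the former is flanked by the methyl-bearing and aryloxy-bearing carbons. That is the substitution pattern of the hydroquinone that a 3-aryloxy-4-hydroxy-4-(prop-1-en-2-yl)cyclobutenone gives on thermal ring expansion.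

## Logic of the disconnections

23 ⇒ 22. The O–CH3 bond on the ring A phenol is restored. The phenol must stay capped throughout: a free ring A hydroxyl would compete in the ether-forming step and would offer a second site for pyranone annulation. The forward step must cleave one aryl methyl ether beside a lactone, a ketone and a tertiary alkyl aryl ether; the ortho formyl group makes this possible by chelation.

22 ⇒ 18 + 19. The pyranone is cut at the ring B carbon–C(=O) bond and at the O–CMe2 bond, and the formyl group is returned to its acetal. This removes a ring and five carbons in one operation. The forward step must acylate the ring B carbon between hydroxyl and methyl, not the one between the two oxygens, and must not disturb the lactone.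

18 ⇒ 17. The lactone O–C(=O) bond is cut. Only the ring B hydroxyl beside the ether oxygen can reach the ester, so there is no site problem. The forward step must push an alkyl-to-aryl ester exchange forward and keep oxygen away from the hydroquinone.

17 ⇒ 14 (key). Ring B is opened at the bond between the carbon bearing the para hydroxyl and the unsubstituted carbon next to the methyl-bearing carbon, and folded back into a four-membered ring. A pentasubstituted arene becomes a cyclobutenone with one stereocentre of no consequence. The forward step needs the propenyl group to rotate inward on ring opening.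

14 ⇒ 11 + 12 (through 13). The bond between the carbinol carbon and the propenyl group is cut. The forward step needs 1,2-addition to the ketone carbonyl beside the aryloxy carbon, in preference to the vinylogous ester carbonyl, the ring A ester and the aryloxy-bearing carbon.

11 ⇒ 5 + 10. The vinyl carbon–oxygen bond of the future diaryl ether is cut. Forming it by addition–elimination on a vinylogous acid chloride avoids any metal-mediated coupling at a doubly ortho-substituted phenol. The forward step needs a phenol nucleophilic enough despite its hydrogen bond to the ester.

10 ⇒ 9 ⇒ 8 ⇒ 6. C–Cl goes back to C–OH, then to C–O-isopropyl, and the ring C–H goes back to a second C–O-isopropyl. These are functional-group changes on a four-carbon ring that is bought at the squaric acid oxidation level. The forward demand is a single hydride delivery to 6.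

5 ⇒ 4 ⇒ 2 ⇒ 1. The acetal returns to the aldehyde, the ring A carbon–CHO bond is cut, and the O–CH3 bond is cut. The forward demands are mono-methylation of the hydroxyl that is not hydrogen-bonded to the ester, and formylation at the only open position ortho to the remaining phenol.

## Other disconnections considered

Alternative 1: The lactone oxygen is removed retrosynthetically, so the seven-membered ring contracts to the pyranone of the xanthone (3-acetoxy-6-methoxy-1,8-dimethyl-9-oxo-9H-xanthen-4-yl)methylene diacetate A1. In the forward key step trifluoroperacetic acid A2 would add to the xanthone carbonyl. The ring B carbon para to methoxy would then migrate to oxygen (Baeyer–Villiger), forming the aryl–O and O–C(=O) bonds together and giving the depsidone triester A3.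
- In its favour: both arenes would come from orcinol-type aromatics with the oxygen pattern already in place, and a xanthone of this kind is a short acylation/cyclodehydration away. Migratory aptitude should favour the electron-rich ring B carbon over the ring A carbon, which carries acetoxy and acylal groups.
- Against it here: a xanthone carbonyl is a doubly vinylogous ester and a poor acceptor for the peracid. A peracid strong enough to add would also threaten the electron-rich ring B by hydroxylation. The aldehyde has to be hidden as an acylal to avoid Dakin oxidation. After A3 the route still needs removal of three acetates without opening the lactone, cleavage of a ring B methyl ether that has no chelating neighbour, and the same pyranone annulation as step 11.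
- Comparison: on structure, Alternative 1 is the better plan up to its key step, since no ring is built from non-aromatic carbon and about eight steps to 14 shrink to perhaps five. On mechanism, it rests on a migration from a reluctant carbonyl, whereas the chosen plan rests on a torquoselective ring opening that is general for 4-hydroxycyclobutenones. On step economy, the gain before the key step is lost afterwards (four or five operations against three), so the totals are about equal.

Alternative 2: The pyran ring is cut at the O–CMe2 bond and at the benzylic carbon–CH2 bond. This leads back to the dialdehyde 7-hydroxy-3-methoxy-1,9-dimethyl-11-oxo-11H-dibenzo[b,e][1,4]dioxepine-4,8-dicarbaldehyde A4 and 2-methylpropene A5. In the forward key step acid and trimethyl orthoformate A6 would turn the ring B salicylaldehyde into the methoxy ortho-quinone methide A7 (a 2-hydroxybenzyl oxocarbenium ion in its protonated form). A7 would add A5 in a polar hetero-Diels–Alder reaction to give the racemic 4-methoxychroman A8.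
- In its favour: the acid is mild and leaves the lactone alone, and the position of the pyran fusion is fixed by where the formyl group sits. On this point it is better than step 11 of the chosen plan.
- Against it here: it does nothing for ring B or the diaryl ether, which still have to be made some other way. It needs a second formylation, at exactly the ring B carbon whose selectivity is the open question in step 11. It creates a stereocentre only to destroy it. A8 is at the wrong oxidation level, so the benzylic methyl ether must be oxidised to the ketone in the presence of an aryl aldehyde before demethylation.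
- Comparison: on structure, this is a disconnection of the pyranone only and could in principle replace step 11 rather than the chosen key step. On mechanism, it is the equal of the chosen plan in relying on a pericyclic bond formation with built-in regiochemistry. On step economy, it is worse by about two to three steps (formylation, oxidation-level correction).

Alternative 3: Ring A is cut at two bonds, from the carboxyl-bearing carbon to the aryloxy carbon and from the methoxy carbon to the carbon that will carry the formyl group. The precursor is the tethered ester 7-[(3-{[tert-butyl(dimethyl)silyl]oxy}prop-1-yn-1-yl)oxy]-2,2,5-trimethyl-4-oxochroman-6-yl 3-methoxy-5-methyl-2-oxo-2H-pyran-6-carboxylate A9. On heating, the pyrone would add across its 3- and 6-positions to the ynol ether (intramolecular Diels–Alder). Loss of carbon dioxide A10 from the bridged adduct would then give ring A and the seven-membered lactone together in the silyl ether A11.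
- In its favour: the hexasubstituted ring A is assembled with complete regiocontrol by the tether. The electron-poor pyrone ester and the electron-rich ynol ether are well matched. The chromanone is already present, so no late acid annulation and no lactonisation equilibrium arise; on these two points it is better than the chosen plan.
- Against it here: A9 presupposes a fully built ring B chromanone with two differentiated ortho oxygens, which is the very problem the chosen key step solves. Aryl ynol ethers are made with strong base and hydrolyse easily, which conflicts with the ketone and the aryl ester. The pyrone acid needs its own synthesis. The seven-membered ring must form inside a bridged transition state. Three steps remain after A11 (desilylation, oxidation, demethylation).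
- Comparison: on structure, the two plans are mirror images, one building ring A and one ring B by a pericyclic step. On mechanism, both are metal-free and thermally driven, and are equals in that respect. On step economy, Alternative 3 is clearly longer because both fragments are multi-step.

Key step: step 9

Assumption: diisopropyl squarate 6 is taken as the catalogue form of squaric acid (its azeotropic diester with propan-2-ol), so the count starts from 6.

## Route

Step 1
Reactants: 1 methyl orsellinate (methyl 2,4-dihydroxy-6-methylbenzoate)
Product: 2 methyl 2-hydroxy-4-methoxy-6-methylbenzoate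
Conditions: MeI (1.1 equiv), K2CO3 (1.2 equiv), acetone, 25–40 °C
Reagents that add atoms: iodomethane, CI
Why: Williamson ether synthesis; the 2-hydroxyl is held in a hydrogen bond to the ester carbonyl, so the 4-hydroxyl is deprotonated and methylated first, and one equivalent of MeI limits double methylation.

Step 2
Reactants: 2 methyl 2-hydroxy-4-methoxy-6-methylbenzoate
Product: 4 methyl 3-formyl-2-hydroxy-4-methoxy-6-methylbenzoate, via hydroxymethyl phenol 3 (not isolated)
Conditions: MgCl2 (2 equiv), Et3N (4 equiv), (CH2O)n (6 equiv), MeCN, 80 °C; then 1 M HCl
Reagents that add atoms: formaldehyde (from paraformaldehyde), C=O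
Why: Magnesium-phenoxide-directed ortho-formylation (aldol-type attack on coordinated formaldehyde, then Oppenauer-type hydride transfer to a second formaldehyde); the phenol has only one open ortho position, which is also ortho to methoxy, so the formyl group can only enter between hydroxyl and methoxy.

Step 3
Reactants: 4 methyl 3-formyl-2-hydroxy-4-methoxy-6-methylbenzoate
Product: 5 methyl 3-(1,3-dioxolan-2-yl)-2-hydroxy-4-methoxy-6-methylbenzoate
Conditions: HOCH2CH2OH (5 equiv), p-TsOH·H2O (5 mol%), toluene, reflux, Dean–Stark; Et3N quench
Reagents that add atoms: ethane-1,2-diol, OCCO
Why: Acid-catalysed acetalisation driven by azeotropic removal of water; the phenol stays hydrogen-bonded to the hindered ester, which does not exchange with the diol, and the acetal is needed only to carry the formyl carbon through the organolithium step.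

Step 4
Reactants: 6 diisopropyl squarate (3,4-di(propan-2-yloxy)cyclobut-3-ene-1,2-dione)
Product: 8 3-(propan-2-yloxy)cyclobut-3-ene-1,2-dione, via hydroxycyclobutenone 7 (not isolated)
Conditions: LiAlH(OtBu)3 (1.05 equiv), THF, −78 → −20 °C; then conc. HCl (cat.), CH2Cl2, 25 °C
Reagents that add atoms: none
Why: 1,2-Hydride addition of a bulky alkoxyaluminium hydride to one squarate carbonyl, then acid-induced allylic transposition with loss of propan-2-ol, which turns the carbinol carbon into the vinylic CH; this is the established reduction route to alkyl semisquarates.

Step 5
Reactants: 8 3-(propan-2-yloxy)cyclobut-3-ene-1,2-dione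
Product: 9 3-hydroxycyclobut-3-ene-1,2-dione (semisquaric acid)
Conditions: 6 M aq. HCl, 25 → 50 °C; evaporate, toluene azeotrope
Reagents that add atoms: water, O
Why: Hydrolysis of a vinylogous ester by addition–elimination of water at the alkoxy-bearing carbon; the product is a strong vinylogous acid and is simply dried for the next step.

Step 6
Reactants: 9 3-hydroxycyclobut-3-ene-1,2-dione (semisquaric acid)
Product: 10 3-chlorocyclobut-3-ene-1,2-dione
Conditions: (COCl)2 (1.2 equiv), DMF (cat.), CH2Cl2, 0 → 25 °C; evaporate, use at once
Reagents that add atoms: oxalyl chloride, O=C(Cl)C(Cl)=O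
Why: Conversion of a vinylogous carboxylic acid into its vinylogous acid chloride through the chloroiminium (Vilsmeier-type) activation used for acid chlorides; the moisture-sensitive product is not stored.

Step 7
Reactants: 5 methyl 3-(1,3-dioxolan-2-yl)-2-hydroxy-4-methoxy-6-methylbenzoate; 10 3-chlorocyclobut-3-ene-1,2-dione
Product: 11 methyl 3-(1,3-dioxolan-2-yl)-2-[(3,4-dioxocyclobut-1-en-1-yl)oxy]-4-methoxy-6-methylbenzoate
Conditions: i-Pr2NEt (1.2 equiv), CH2Cl2, −40 → 0 °C
Reagents that add atoms: none
Why: Addition–elimination of the phenol on a vinylogous acid chloride (an O-acylation in type); the small, flat and very electrophilic four-membered ring tolerates the two ortho substituents of the phenol, and the hindered amine only takes up HCl.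

Step 8
Reactants: 11 methyl 3-(1,3-dioxolan-2-yl)-2-[(3,4-dioxocyclobut-1-en-1-yl)oxy]-4-methoxy-6-methylbenzoate; 12 2-bromopropene
Product: 14 methyl 3-(1,3-dioxolan-2-yl)-2-{[4-hydroxy-3-oxo-4-(prop-1-en-2-yl)cyclobut-1-en-1-yl]oxy}-4-methoxy-6-methylbenzoate (racemic), via isopropenyllithium 13 (not isolated)
Conditions: 12, t-BuLi (2 equiv), Et2O, −78 °C; then added to 11 (1.05 equiv of 13), THF, −78 °C; aq. NH4Cl at −78 °C
Reagents that add atoms: none
Why: Halogen–lithium exchange, then 1,2-addition to the ketone carbonyl beside the aryloxy carbon, since the other carbonyl is deactivated as a vinylogous ester and the di-ortho-substituted benzoate is shielded at −78 °C. The new carbinol centre forms as a racemate, which is of no consequence because step 9 erases it.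

Step 9
Reactants: 14 methyl 3-(1,3-dioxolan-2-yl)-2-{[4-hydroxy-3-oxo-4-(prop-1-en-2-yl)cyclobut-1-en-1-yl]oxy}-4-methoxy-6-methylbenzoate (racemic)
Product: 17 methyl 2-(2,5-dihydroxy-3-methylphenoxy)-3-(1,3-dioxolan-2-yl)-4-methoxy-6-methylbenzoate, via dienylketene 15 (not isolated), via cyclohexadienone 16 (not isolated)
Conditions: toluene (degassed, 0.02 M, base-washed glassware), 110 °C, Ar
Reagents that add atoms: none
Why: Heating should open the cyclobutenone by a thermal conrotatory 4π electrocyclic cleavage of the bond between the carbonyl carbon and the carbinol carbon, giving dienylketene 15. The hydroxyl is the better donor and rotates outward, so the prop-1-en-2-yl group rotates inward and ends up cis to the ketene across the new enol double bond. A thermal disrotatory 6π electrocyclisation then joins the ketene carbon to the CH2 terminus of the propenyl group, the single new skeletal bond, and closes ring B as the all-carbon six-membered cyclohexa-2,4-dienone 16. Enolisation of 16, driven by aromatisation, gives hydroquinone 17. Connectivity fixes the regiochemistry: the ketene carbonyl becomes the hydroxyl para to the carbinol-derived hydroxyl, and the latter sits between the aryloxy and methyl carbons. The closest known reaction type is the Moore rearrangement of 4-alkenyl-4-hydroxycyclobutenones made from squaric acid derivatives. No stereocentre is formed, and the one in 14 disappears. The selectivity needed is ring closure at carbon rather than capture of the ketene by the hydroxyl; the outward rotation of the hydroxyl secures this, and neutral, oxygen-free conditions protect the acetal and the hydroquinone.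

Step 10
Reactants: 17 methyl 2-(2,5-dihydroxy-3-methylphenoxy)-3-(1,3-dioxolan-2-yl)-4-methoxy-6-methylbenzoate
Product: 18 4-(1,3-dioxolan-2-yl)-7-hydroxy-3-methoxy-1,9-dimethyl-11H-dibenzo[b,e][1,4]dioxepin-11-one
Conditions: K2CO3 (1.5 equiv), powdered 5 Å molecular sieves, DMF (degassed, 0.01 M), 70 °C, Ar; then aq. NaH2PO4
Reagents that add atoms: none
Why: Base-mediated intramolecular transesterification (7-exo-trig lactonisation); only the phenoxide beside the ether oxygen can reach the ester, and trapping of methanol by the sieves pulls the alkyl-to-aryl ester exchange forward. The acetal keeps ring A electron-rich, which disfavours a Smiles-type aryl shift, and exclusion of oxygen protects the hydroquinone.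

Step 11
Reactants: 18 4-(1,3-dioxolan-2-yl)-7-hydroxy-3-methoxy-1,9-dimethyl-11H-dibenzo[b,e][1,4]dioxepin-11-one; 19 3-methylbut-2-enoic acid
Product: 22 O-methylmollicellin B (ring A methyl ether of 23), via aryl enone 20 (not isolated), via acetal chromanone 21 (not isolated)
Conditions: 19 (1.3 equiv), P2O5/MeSO3H (1:10 w/w), 50 °C; then ice–water, 25 °C
Reagents that add atoms: water, O
Why: Friedel–Crafts acylation by the activated acid ortho to the only free phenol, then 6-endo-trig oxa-Michael closure of the pyranone; the carbon between hydroxyl and methyl is para to the ether oxygen and should be preferred over the carbon between two oxygens, as in acylations of 3,4-dioxygenated phenols. Ring A is deactivated and its phenol is capped, and the acetal is hydrolysed in the aqueous acidic quench.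

Step 12
Reactants: 22 O-methylmollicellin B (ring A methyl ether of 23)
Product: 23 mollicellin B
Conditions: BCl3 (3 equiv), CH2Cl2, −78 → 0 °C; then H2O
Reagents that add atoms: none
Why: Chelation-controlled Lewis-acid demethylation; boron binds the formyl oxygen and the ortho methoxy oxygen and chloride removes the methyl group, while the lactone and the tertiary chroman ether, which have no chelating neighbour, should survive at low temperature.

## Compound list

1 | methyl orsellinate (methyl 2,4-dihydroxy-6-methylbenzoate) | COC(=O)c1c(C)cc(O)cc1O | starting material
2 | methyl 2-hydroxy-4-methoxy-6-methylbenzoate | COC(=O)c1c(C)cc(OC)cc1O | intermediate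
3 | methyl 2-hydroxy-3-(hydroxymethyl)-4-methoxy-6-methylbenzoate, formed in the flask and not isolated | COC(=O)c1c(C)cc(OC)c(CO)c1O | intermediate
4 | methyl 3-formyl-2-hydroxy-4-methoxy-6-methylbenzoate | COC(=O)c1c(C)cc(OC)c(C=O)c1O | intermediate
5 | methyl 3-(1,3-dioxolan-2-yl)-2-hydroxy-4-methoxy-6-methylbenzoate | COC(=O)c1c(C)cc(OC)c(C2OCCO2)c1O | intermediate
6 | diisopropyl squarate (3,4-di(propan-2-yloxy)cyclobut-3-ene-1,2-dione) | CC(C)OC1=C(OC(C)C)C(=O)C1=O | starting material
7 | 4-hydroxy-2,3-di(propan-2-yloxy)cyclobut-2-en-1-one, racemic, formed in the flask and not isolated | CC(C)OC1=C(OC(C)C)C(O)C1=O | intermediate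
8 | 3-(propan-2-yloxy)cyclobut-3-ene-1,2-dione | CC(C)OC1=CC(=O)C1=O | intermediate
9 | 3-hydroxycyclobut-3-ene-1,2-dione (semisquaric acid) | OC1=CC(=O)C1=O | intermediate
10 | 3-chlorocyclobut-3-ene-1,2-dione | ClC1=CC(=O)C1=O | intermediate
11 | methyl 3-(1,3-dioxolan-2-yl)-2-[(3,4-dioxocyclobut-1-en-1-yl)oxy]-4-methoxy-6-methylbenzoate | COC(=O)c1c(C)cc(OC)c(C2OCCO2)c1OC1=CC(=O)C1=O | intermediate
12 | 2-bromopropene | CC(Br)=C | starting material
13 | isopropenyllithium (prop-1-en-2-yllithium), formed in the flask and not isolated | [Li]C(C)=C | intermediate
14 | methyl 3-(1,3-dioxolan-2-yl)-2-{[4-hydroxy-3-oxo-4-(prop-1-en-2-yl)cyclobut-1-en-1-yl]oxy}-4-methoxy-6-methylbenzoate, racemic | COC(=O)c1c(C)cc(OC)c(C2OCCO2)c1OC1=CC(=O)C1(O)C(C)=C | intermediate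
15 | methyl 3-(1,3-dioxolan-2-yl)-2-{[(3Z)-4-hydroxy-5-methyl-1-oxohexa-1,3,5-trien-3-yl]oxy}-4-methoxy-6-methylbenzoate (dienylketene), formed in the flask and not isolated | COC(=O)c1c(C)cc(OC)c(C2OCCO2)c1O/C(C=C=O)=C(\O)C(C)=C | intermediate
16 | methyl 3-(1,3-dioxolan-2-yl)-2-[(6-hydroxy-5-methyl-3-oxocyclohexa-1,5-dien-1-yl)oxy]-4-methoxy-6-methylbenzoate, formed in the flask and not isolated | COC(=O)c1c(C)cc(OC)c(C2OCCO2)c1OC1=CC(=O)CC(C)=C1O | intermediate
17 | methyl 2-(2,5-dihydroxy-3-methylphenoxy)-3-(1,3-dioxolan-2-yl)-4-methoxy-6-methylbenzoate | COC(=O)c1c(C)cc(OC)c(C2OCCO2)c1Oc1cc(O)cc(C)c1O | intermediate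
18 | 4-(1,3-dioxolan-2-yl)-7-hydroxy-3-methoxy-1,9-dimethyl-11H-dibenzo[b,e][1,4]dioxepin-11-one | Cc1cc(OC)c(C2OCCO2)c2c1C(=O)Oc1c(C)cc(O)cc1O2 | intermediate
19 | 3-methylbut-2-enoic acid | CC(C)=CC(=O)O | starting material
20 | 4-(1,3-dioxolan-2-yl)-7-hydroxy-3-methoxy-1,9-dimethyl-8-(3-methylbut-2-enoyl)-11H-dibenzo[b,e][1,4]dioxepin-11-one, formed in the flask and not isolated | Cc1cc(OC)c(C2OCCO2)c2c1C(=O)Oc1c(C)c(C(=O)C=C(C)C)c(O)cc1O2 | intermediate
21 | ethylene acetal of 22 (pyranone closed, 1,3-dioxolan-2-yl in place of formyl), formed in the flask and not isolated | Cc1cc(OC)c(C2OCCO2)c2c1C(=O)Oc1c(cc3c(c1C)C(=O)CC(C)(C)O3)O2 | intermediate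
22 | O-methylmollicellin B (ring A methyl ether of 23) | Cc1cc(OC)c(C=O)c2c1C(=O)Oc1c(cc3c(c1C)C(=O)CC(C)(C)O3)O2 | intermediate
23 | mollicellin B | Cc1cc(O)c(C=O)c2c1C(=O)Oc1c(cc3c(c1C)C(=O)CC(C)(C)O3)O2 | target

## Step count and least certain steps

Total step count: 12. Longest linear sequence: 9 steps (from 1 through steps 1–3 and 7–12; the branch from 6 through steps 4–6 and 7–12 is equally long).

Step 9 (key step). The most likely failure is a loss of torquoselectivity, with the hydroxyl turning inward and adding to the ketene instead of the propenyl group cyclising. Ionisation of the tertiary allylic alcohol or loss of the acetal through adventitious acid at 110 °C is the second concern. The fallback sets out from 14. It is silylated (Me3SiCl, Et3N, CH2Cl2) to the trimethylsilyl ether F1, whose silyloxy group is still the outward-turning donor but can no longer add to the ketene. Thermolysis in toluene should then give the mono-silylated hydroquinone F2, and Bu4NF buffered with AcOH returns the route to 17.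

Step 11. Acylation could take place at the ring B carbon between the two oxygens. The hot sulfonic acid medium could also promote an acyl shift of the aryl ester lactone onto ring B, or alkylation of another molecule by the acetal-derived oxocarbenium ion. The fallback sets out from 18 and avoids strong acid. Steglich esterification with 19 (EDC·HCl, DMAP, CH2Cl2) gives the aryl 3-methylbut-2-enoate F3. A photo-Fries rearrangement (300 nm, degassed benzene) moves the acyl group to the ortho carbon to give 20, this time isolated. The positions ortho and para to the lactone oxygen are all substituted, so the lactone chromophore has no productive path of its own. DBU closes 20 to 21, and dilute aqueous acid removes the acetal, returning the route at 22.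

Step 10. Exchange of an alkyl ester for an aryl ester is uphill, so the lactone may reopen through methanol or methoxide left in the mixture. Autoxidation of the doubly deprotonated hydroquinone is the second danger. The fallback sets out from 17. SN2 demethylation of the hindered ester with LiI in pyridine at reflux under argon gives the carboxylic acid F4. Carbodiimide lactonisation (EDC·HCl, DMAP cat., CH2Cl2, high dilution), which is irreversible, returns the route at 18.

Step 8. The strongly basic lithium reagent may add to the aryloxy-bearing carbon and expel the ring A phenoxide (addition–elimination), or attack the second carbonyl. The fallback sets out from 11 and changes the organometallic, not the substrate. Commercial isopropenylmagnesium bromide is transmetallated with anhydrous CeCl3 (THF, −78 °C) to a cerium reagent of low basicity with a strong preference for 1,2-addition to ketones. It returns the route at 14 and makes no new compound.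

Step 7. The vinylogous acid chloride 10 may hydrolyse or oligomerise before the hindered, hydrogen-bonded phenol attacks, and the amine may react with 10 itself. The fallback sets out from 5 and uses commercial, crystalline 3,4-dichlorocyclobut-3-ene-1,2-dione (ClC1=C(Cl)C(=O)C1=O) with i-Pr2NEt to give the aryloxy chloro dione F5. Hydrodechlorination of this vinylogous acid chloride with Bu3SnH and catalytic Pd(PPh3)4 (zerovalent palladium), in the manner of acid chloride to aldehyde reductions, returns the route at 11. This path also makes steps 4–6 unnecessary.

## Further compounds

F1 | step 9 | methyl 3-(1,3-dioxolan-2-yl)-4-methoxy-6-methyl-2-{[3-oxo-4-(prop-1-en-2-yl)-4-(trimethylsilyloxy)cyclobut-1-en-1-yl]oxy}benzoate, racemic | COC(=O)c1c(C)cc(OC)c(C2OCCO2)c1OC1=CC(=O)C1(O[Si](C)(C)C)C(C)=C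
F2 | step 9 | methyl 3-(1,3-dioxolan-2-yl)-2-[5-hydroxy-3-methyl-2-(trimethylsilyloxy)phenoxy]-4-methoxy-6-methylbenzoate | COC(=O)c1c(C)cc(OC)c(C2OCCO2)c1Oc1cc(O)cc(C)c1O[Si](C)(C)C
F3 | step 11 | 4-(1,3-dioxolan-2-yl)-3-methoxy-1,9-dimethyl-11-oxo-11H-dibenzo[b,e][1,4]dioxepin-7-yl 3-methylbut-2-enoate | Cc1cc(OC)c(C2OCCO2)c2c1C(=O)Oc1c(C)cc(OC(=O)C=C(C)C)cc1O2
F4 | step 10 | 2-(2,5-dihydroxy-3-methylphenoxy)-3-(1,3-dioxolan-2-yl)-4-methoxy-6-methylbenzoic acid | OC(=O)c1c(C)cc(OC)c(C2OCCO2)c1Oc1cc(O)cc(C)c1O
F0 | step 8 | none | none
F5 | step 7 | methyl 2-[(2-chloro-3,4-dioxocyclobut-1-en-1-yl)oxy]-3-(1,3-dioxolan-2-yl)-4-methoxy-6-methylbenzoate | COC(=O)c1c(C)cc(OC)c(C2OCCO2)c1OC1=C(Cl)C(=O)C1=O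
A1 | alternative 1 | (3-acetoxy-6-methoxy-1,8-dimethyl-9-oxo-9H-xanthen-4-yl)methylene diacetate | Cc1cc(OC(C)=O)c(C(OC(C)=O)OC(C)=O)c2c1C(=O)c1c(C)cc(OC)cc1O2
A2 | alternative 1 | trifluoroperacetic acid | OOC(=O)C(F)(F)F
A3 | alternative 1 | (3-acetoxy-7-methoxy-1,9-dimethyl-11-oxo-11H-dibenzo[b,e][1,4]dioxepin-4-yl)methylene diacetate | Cc1cc(OC(C)=O)c(C(OC(C)=O)OC(C)=O)c2c1C(=O)Oc1c(C)cc(OC)cc1O2
A4 | alternative 2 | 7-hydroxy-3-methoxy-1,9-dimethyl-11-oxo-11H-dibenzo[b,e][1,4]dioxepine-4,8-dicarbaldehyde | Cc1cc(OC)c(C=O)c2c1C(=O)Oc1c(C)c(C=O)c(O)cc1O2
A5 | alternative 2 | 2-methylpropene | CC(C)=C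
A6 | alternative 2 | trimethyl orthoformate | COC(OC)OC
A7 | alternative 2 | methoxy ortho-quinone methide of A4 (ring B as 6-(methoxymethylidene)cyclohexa-2,4-dienone; geometry of the exocyclic alkene left open) | Cc1cc(OC)c(C=O)c2c1C(=O)OC1=C(C)C(=COC)C(=O)C=C1O2
A8 | alternative 2 | 4-methoxy-2,2-dimethylchroman-fused depsidone (22 with CH(OCH3) in place of the pyranone carbonyl), racemic | Cc1cc(OC)c(C=O)c2c1C(=O)Oc1c(cc3c(c1C)C(OC)CC(C)(C)O3)O2
A9 | alternative 3 | 7-[(3-{[tert-butyl(dimethyl)silyl]oxy}prop-1-yn-1-yl)oxy]-2,2,5-trimethyl-4-oxochroman-6-yl 3-methoxy-5-methyl-2-oxo-2H-pyran-6-carboxylate | COC1=CC(C)=C(C(=O)Oc2c(C)c3c(cc2OC#CCO[Si](C)(C)C(C)(C)C)OC(C)(C)CC3=O)OC1=O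
A10 | alternative 3 | carbon dioxide | O=C=O
A11 | alternative 3 | depsidone with ring A methyl ether and tert-butyldimethylsilyloxymethyl group (22 with CH2OSi(CH3)2C(CH3)3 in place of formyl) | Cc1cc(OC)c(CO[Si](C)(C)C(C)(C)C)c2c1C(=O)Oc1c(cc3c(c1C)C(=O)CC(C)(C)O3)O2
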